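**Retrosynthetic overview** (atom numbers are those of the acid chain, C1 = CO2H)

1. The acid is taken back to a (2Z)-allylic TIPS ether (desilylation, then two-stage oxidation of CH2OH to CO2H).
2. Key disconnection: C5–C6 together with C5–isopropenyl, in a one-flask union of three components: the α-lithiated benzoate of the C12 furan fragment, a (2E,6Z)-farnesyl pinacol boronate and isopropenyllithium (lithiation–borylation with 1,2-metallate shift, then Zweifel olefination).
3. Enabling feature: C5 is the only stereocentre, a tertiary C–H carbon whose three carbon neighbours are C4 (CH2), the allylic C6H2 of the farnesyl-type chain and the sp2 carbon of an isopropenyl group. C5 can therefore start as an O-bearing CH2 (carbenoid carbon) that receives C6 from boron, and the boron left on C5 is traded for the isopropenyl group.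
4. Fragments: the 2Z alkene comes from a Still–Gennari olefination (3-(furan-3-yl)propanal plus an α-alkylated phosphonate); the 7E alkene comes from a 1,4-hydroboration of (Z)-β-farnesene, and the 11Z alkene is bought with nerylacetone.
5. No ring is formed: the only ring, the 3-substituted furan, enters intact with 3-bromofuran and lies far from C5.

Key step: step 11

Remark: the target is read as (2Z,5R,7E,11Z); nerylacetone 16 is taken as the commercial (5Z) isomer of high geometric purity.

**Route**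

Step 1
Reactants: 1 2,4,6-triisopropylbenzoic acid; 2 1,3-diiodopropane
Product: 3 3-iodopropyl 2,4,6-triisopropylbenzoate
Conditions: K2CO3, DMF, 23 °C (2 in excess)
Reagents that add atoms: none
Why: O-alkylation of the carboxylate (SN2) avoids acyl substitution at the very hindered carbonyl, and the excess of diiodide should hold back double substitution.

Step 2
Reactants: 4 methyl 2-[bis(2,2,2-trifluoroethoxy)phosphoryl]acetate; 3 3-iodopropyl 2,4,6-triisopropylbenzoate
Product: 6 methyl 2-[bis(2,2,2-trifluoroethoxy)phosphoryl]-5-[(2,4,6-triisopropylbenzoyl)oxy]pentanoate (racemic), via sodium phosphonoacetate carbanion 5 (not isolated)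
Conditions: NaH, DMF, 0 °C; then 3, 0 → 40 °C
Reagents that add atoms: none
Why: C-alkylation of the stabilised phosphonoacetate carbanion with a primary iodide (SN2) is the usual way to α-substituted Still–Gennari reagents, and the racemic α-centre disappears in step 5.

Step 3
Reactants: 7 3-bromofuran; 8 oxetane
Product: 10 3-(furan-3-yl)propan-1-ol, via 3-lithiofuran 9 (not isolated)
Conditions: n-BuLi, THF, –78 °C; then oxetane, BF3·OEt2, –78 °C
Reagents that add atoms: none
Why: Bromine–lithium exchange at –78 °C should give 3-lithiofuran without drift to the 2-lithio isomer, and the BF3-activated oxetane is opened by the organolithium (SN2 ring opening).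

Step 4
Reactants: 10 3-(furan-3-yl)propan-1-ol
Product: 11 3-(furan-3-yl)propanal
Conditions: IBX, EtOAc, 75 °C
Reagents that add atoms: none
Why: IBX oxidation of a primary alcohol stops at the aldehyde and should leave the furan untouched.

Step 5
Reactants: 6 methyl 2-[bis(2,2,2-trifluoroethoxy)phosphoryl]-5-[(2,4,6-triisopropylbenzoyl)oxy]pentanoate; 11 3-(furan-3-yl)propanal
Product: 13 methyl (2Z)-5-(furan-3-yl)-2-{3-[(2,4,6-triisopropylbenzoyl)oxy]propyl}pent-2-enoate, via potassium phosphonate carbanion 12 (not isolated)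
Conditions: KN(SiMe3)2, 18-crown-6, THF, –78 °C; then 11
Reagents that add atoms: none
Why: Still–Gennari olefination, in which the electron-poor bis(trifluoroethyl) phosphonate and the crown-complexed potassium ion make elimination faster than equilibration, so the kinetic (Z)-enoate with the ester cis to the furylethyl group should form.

Step 6
Reactants: 13 methyl (2Z)-5-(furan-3-yl)-2-{3-[(2,4,6-triisopropylbenzoyl)oxy]propyl}pent-2-enoate
Product: 14 (4Z)-7-(furan-3-yl)-4-(hydroxymethyl)hept-4-en-1-yl 2,4,6-triisopropylbenzoate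
Conditions: i-Bu2AlH, CH2Cl2, –78 °C
Reagents that add atoms: none
Why: 1,2-Reduction of the conjugated methyl ester by i-Bu2AlH at low temperature should leave the alkene geometry and the sterically shielded triisopropylbenzoate untouched.

Step 7
Reactants: 14 (4Z)-7-(furan-3-yl)-4-(hydroxymethyl)hept-4-en-1-yl 2,4,6-triisopropylbenzoate
Product: 15 (4Z)-7-(furan-3-yl)-4-{[(triisopropylsilyl)oxy]methyl}hept-4-en-1-yl 2,4,6-triisopropylbenzoate
Conditions: TIPSCl, imidazole, DMF, 23 °C
Reagents that add atoms: chlorotriisopropylsilane, CC(C)[Si](Cl)(C(C)C)C(C)C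
Why: Silylation of the primary allylic alcohol gives a bulky ether that should survive s-BuLi, I2 and NaOMe and that hinders metalation at the allylic O–CH2.

Step 8
Reactants: 16 nerylacetone, (5Z)-6,10-dimethylundeca-5,9-dien-2-one
Product: 18 (5Z)-6,10-dimethylundeca-1,5,9-trien-2-yl trifluoromethanesulfonate, via lithium enolate 17 (not isolated)
Conditions: LiN(i-Pr)2, THF, –78 °C; then PhNTf2, –78 → 0 °C
Reagents that add atoms: N-phenylbis(trifluoromethanesulfonimide), O=S(=O)(N(c1ccccc1)S(=O)(=O)C(F)(F)F)C(F)(F)F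
Why: Kinetic deprotonation of the methyl ketone gives the less substituted enolate, which is O-triflated.

Step 9
Reactants: 18 (5Z)-6,10-dimethylundeca-1,5,9-trien-2-yl trifluoromethanesulfonate; 19 tributyl(vinyl)stannane
Product: 20 (Z)-β-farnesene, (6Z)-7,11-dimethyl-3-methylidenedodeca-1,6,10-triene
Conditions: Pd(PPh3)4 (zerovalent palladium, cat.), LiCl, THF, 65 °C
Reagents that add atoms: none
Why: Stille coupling of an alkenyl triflate with a vinylstannane gives the 2-substituted 1,3-diene and does not involve the remote Z alkene.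

Step 10
Reactants: 20 (Z)-β-farnesene
Product: 21 4,4,5,5-tetramethyl-2-[(2E,6Z)-3,7,11-trimethyldodeca-2,6,10-trien-1-yl]-1,3,2-dioxaborolane
Conditions: HBpin, FeCl2(L) cat. (L = N-aryl 2-pyridylmethanimine), Mg cat., Et2O, 23 °C
Reagents that add atoms: pinacolborane, [H]B1OC(C)(C)C(C)(C)O1
Why: Iron-catalysed 1,4-hydroboration of a 2-substituted 1,3-diene through an s-cis-bound diene puts hydride on the methylidene carbon and boron on the unsubstituted terminus, so the new methyl and the CH2B group should end cis (the 2E allylboronate) while the isolated alkenes stay untouched.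

Step 11
Reactants: 15 (4Z)-7-(furan-3-yl)-4-{[(triisopropylsilyl)oxy]methyl}hept-4-en-1-yl 2,4,6-triisopropylbenzoate; 21 4,4,5,5-tetramethyl-2-[(2E,6Z)-3,7,11-trimethyldodeca-2,6,10-trien-1-yl]-1,3,2-dioxaborolane; 22 2-bromopropene
Product: 29 triisopropyl{[(2Z,5R,7E,11Z)-2-[3-(furan-3-yl)propylidene]-8,12,16-trimethyl-5-(prop-1-en-2-yl)heptadeca-7,11,15-trien-1-yl]oxy}silane, via lithiated benzoate 23 (not isolated), via lithium boronate complex 24 (not isolated), via secondary boronic ester 25 (not isolated), via isopropenyllithium 26 (not isolated), via alkenylboronate complex 27 (not isolated), via iodoboronic ester 28 (not isolated)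
Conditions: s-BuLi, (–)-sparteine, Et2O, –78 °C; 21, –78 → 35 °C; then THF, 26 (from 22, t-BuLi, –78 °C), –78 °C; I2, MeOH; NaOMe, –78 → 23 °C
Reagents that add atoms: none
Why: Sparteine-complexed s-BuLi removes the pro-S hydrogen of the O–CH2 group of 15 to give the configurationally stable (S)-carbenoid 23, which adds to the boron of 21 with retention (24); on warming, the intact farnesyl CH2 migrates from boron to carbon anti to the benzoate leaving group (stereospecific 1,2-metallate rearrangement, inversion at carbon), which forms the C5–C6 bond and the (R)-boronic ester 25. Isopropenyllithium 26 then forms boronate 27, iodine activates its alkenyl group, the secondary alkyl group shifts from boron to carbon with retention (28), and methoxide triggers anti-elimination of boron and iodine (Zweifel olefination) to leave the isopropenyl group on C5. The closest known reaction types are the lithiation–borylation of primary triisopropylbenzoates with allylic pinacol boronic esters and the Zweifel olefination of secondary boronic esters with isopropenyllithium, here telescoped in one flask. No ring is closed. The only stereocentre, C5, is set under reagent control by (–)-sparteine in the deprotonation and is carried through one stereospecific inversion and one stereospecific retention, which should give 5R. The step needs deprotonation only at the O–CH2 group (secured by precomplexation of the base to the benzoate carbonyl and by the bulky TIPS ether), 1,2- and not 1,3-transfer of the allyl group (secured by the four-coordinate boronate and the good leaving group), and unchanged alkene geometries (no stage touches the 2Z, 7E or 11Z alkenes).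

Step 12
Reactants: 29 triisopropyl{[(2Z,5R,7E,11Z)-2-[3-(furan-3-yl)propylidene]-8,12,16-trimethyl-5-(prop-1-en-2-yl)heptadeca-7,11,15-trien-1-yl]oxy}silane
Product: 30 (2Z,5R,7E,11Z)-2-[3-(furan-3-yl)propylidene]-8,12,16-trimethyl-5-(prop-1-en-2-yl)heptadeca-7,11,15-trien-1-ol
Conditions: Bu4NF, THF, 0 → 23 °C
Reagents that add atoms: none
Why: Fluoride cleaves the silyl ether, and no other group in 29 is labile to fluoride or mild base.

Step 13
Reactants: 30 (2Z,5R,7E,11Z)-2-[3-(furan-3-yl)propylidene]-8,12,16-trimethyl-5-(prop-1-en-2-yl)heptadeca-7,11,15-trien-1-ol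
Product: 32 (2Z,5R,7E,11Z)-2-[3-(furan-3-yl)propylidene]-8,12,16-trimethyl-5-(prop-1-en-2-yl)heptadeca-7,11,15-trienoic acid, via enal 31 (not isolated)
Conditions: Dess–Martin periodinane, pyridine, CH2Cl2, 0 °C; then NaClO2, NaH2PO4, 2-methyl-2-butene, t-BuOH/H2O, 0 → 23 °C
Reagents that add atoms: sodium chlorite, [Na+].[O-]Cl=O
Why: Buffered Dess–Martin oxidation gives the (Z)-enal, which is oxidised at once under Pinnick conditions, where 2-methyl-2-butene scavenges hypochlorous acid and so should protect the furan and the alkenes; neither stage touches C5.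

**Compound list**

1 | 2,4,6-triisopropylbenzoic acid | CC(C)c1cc(C(C)C)c(C(=O)O)c(C(C)C)c1 | starting material
2 | 1,3-diiodopropane | ICCCI | starting material
3 | 3-iodopropyl 2,4,6-triisopropylbenzoate | CC(C)c1cc(C(C)C)c(C(=O)OCCCI)c(C(C)C)c1 | intermediate
4 | methyl 2-[bis(2,2,2-trifluoroethoxy)phosphoryl]acetate | COC(=O)CP(=O)(OCC(F)(F)F)OCC(F)(F)F | starting material
5 | sodium carbanion of 4 (not isolated) | [Na+].COC(=O)[CH-]P(=O)(OCC(F)(F)F)OCC(F)(F)F | intermediate
6 | methyl 2-[bis(2,2,2-trifluoroethoxy)phosphoryl]-5-[(2,4,6-triisopropylbenzoyl)oxy]pentanoate (racemic) | COC(=O)C(CCCOC(=O)c1c(C(C)C)cc(C(C)C)cc1C(C)C)P(=O)(OCC(F)(F)F)OCC(F)(F)F | intermediate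
7 | 3-bromofuran | Brc1ccoc1 | starting material
8 | oxetane | C1COC1 | starting material
9 | 3-lithiofuran (not isolated) | [Li]c1ccoc1 | intermediate
10 | 3-(furan-3-yl)propan-1-ol | OCCCc1ccoc1 | intermediate
11 | 3-(furan-3-yl)propanal | O=CCCc1ccoc1 | intermediate
12 | potassium carbanion of 6 (not isolated) | [K+].COC(=O)[C-](CCCOC(=O)c1c(C(C)C)cc(C(C)C)cc1C(C)C)P(=O)(OCC(F)(F)F)OCC(F)(F)F | intermediate
13 | methyl (2Z)-5-(furan-3-yl)-2-{3-[(2,4,6-triisopropylbenzoyl)oxy]propyl}pent-2-enoate | O=C(OCCC/C(=C/CCc1ccoc1)C(=O)OC)c1c(C(C)C)cc(C(C)C)cc1C(C)C | intermediate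
14 | (4Z)-7-(furan-3-yl)-4-(hydroxymethyl)hept-4-en-1-yl 2,4,6-triisopropylbenzoate | O=C(OCCC/C(=C/CCc1ccoc1)CO)c1c(C(C)C)cc(C(C)C)cc1C(C)C | intermediate
15 | (4Z)-7-(furan-3-yl)-4-{[(triisopropylsilyl)oxy]methyl}hept-4-en-1-yl 2,4,6-triisopropylbenzoate | O=C(OCCC/C(=C/CCc1ccoc1)CO[Si](C(C)C)(C(C)C)C(C)C)c1c(C(C)C)cc(C(C)C)cc1C(C)C | intermediate
16 | nerylacetone, (5Z)-6,10-dimethylundeca-5,9-dien-2-one | CC(=O)CC/C=C(/C)CCC=C(C)C | starting material
17 | lithium enolate of 16 on the methyl side (not isolated) | [Li+].C=C([O-])CC/C=C(/C)CCC=C(C)C | intermediate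
18 | (5Z)-6,10-dimethylundeca-1,5,9-trien-2-yl trifluoromethanesulfonate | C=C(OS(=O)(=O)C(F)(F)F)CC/C=C(/C)CCC=C(C)C | intermediate
19 | tributyl(vinyl)stannane | C=C[Sn](CCCC)(CCCC)CCCC | starting material
20 | (Z)-β-farnesene, (6Z)-7,11-dimethyl-3-methylidenedodeca-1,6,10-triene | C=CC(=C)CC/C=C(/C)CCC=C(C)C | intermediate
21 | 4,4,5,5-tetramethyl-2-[(2E,6Z)-3,7,11-trimethyldodeca-2,6,10-trien-1-yl]-1,3,2-dioxaborolane | CC1(C)OB(C/C=C(\C)CC/C=C(/C)CCC=C(C)C)OC1(C)C | intermediate
22 | 2-bromopropene | C=C(C)Br | starting material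
23 | (S)-1-lithio derivative of 15 at the O–CH carbon, as its (–)-sparteine complex (not isolated) | O=C(O[C@@H]([Li])CC/C(=C/CCc1ccoc1)CO[Si](C(C)C)(C(C)C)C(C)C)c1c(C(C)C)cc(C(C)C)cc1C(C)C | intermediate
24 | lithium boronate complex of 23 and 21, (S) at the O–CH carbon (not isolated) | O=C(O[C@@H]([B-]1(C/C=C(\C)CC/C=C(/C)CCC=C(C)C)OC(C)(C)C(C)(C)O1)CC/C(=C/CCc1ccoc1)CO[Si](C(C)C)(C(C)C)C(C)C)c1c(C(C)C)cc(C(C)C)cc1C(C)C.[Li+] | intermediate
25 | 4,4,5,5-tetramethyl-2-[(2Z,5R,7E,11Z)-2-[3-(furan-3-yl)propylidene]-8,12,16-trimethyl-1-[(triisopropylsilyl)oxy]heptadeca-7,11,15-trien-5-yl]-1,3,2-dioxaborolane (not isolated) | CC1(C)OB(OC1(C)C)[C@@H](C/C=C(\C)CC/C=C(/C)CCC=C(C)C)CC/C(=C/CCc1ccoc1)CO[Si](C(C)C)(C(C)C)C(C)C | intermediate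
26 | isopropenyllithium (not isolated) | [Li]C(C)=C | intermediate
27 | lithium isopropenyl boronate complex of 25, (R) at C5 (not isolated) | [Li+].C=C(C)[B-]1(OC(C)(C)C(C)(C)O1)[C@@H](C/C=C(\C)CC/C=C(/C)CCC=C(C)C)CC/C(=C/CCc1ccoc1)CO[Si](C(C)C)(C(C)C)C(C)C | intermediate
28 | β-iodo boronic ester, pinB–C(CH3)(CH2I)– on C5, (R) at C5, both epimers at the new quaternary carbon (not isolated) | CC1(C)OB(OC1(C)C)C(C)(CI)[C@@H](C/C=C(\C)CC/C=C(/C)CCC=C(C)C)CC/C(=C/CCc1ccoc1)CO[Si](C(C)C)(C(C)C)C(C)C | intermediate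
29 | triisopropyl{[(2Z,5R,7E,11Z)-2-[3-(furan-3-yl)propylidene]-8,12,16-trimethyl-5-(prop-1-en-2-yl)heptadeca-7,11,15-trien-1-yl]oxy}silane | C=C(C)[C@@H](C/C=C(\C)CC/C=C(/C)CCC=C(C)C)CC/C(=C/CCc1ccoc1)CO[Si](C(C)C)(C(C)C)C(C)C | intermediate
30 | (2Z,5R,7E,11Z)-2-[3-(furan-3-yl)propylidene]-8,12,16-trimethyl-5-(prop-1-en-2-yl)heptadeca-7,11,15-trien-1-ol | C=C(C)[C@@H](C/C=C(\C)CC/C=C(/C)CCC=C(C)C)CC/C(=C/CCc1ccoc1)CO | intermediate
31 | (2Z,5R,7E,11Z)-2-[3-(furan-3-yl)propylidene]-8,12,16-trimethyl-5-(prop-1-en-2-yl)heptadeca-7,11,15-trienal (not isolated) | C=C(C)[C@@H](C/C=C(\C)CC/C=C(/C)CCC=C(C)C)CC/C(=C/CCc1ccoc1)C=O | intermediate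
32 | (2Z,5R,7E,11Z)-2-[3-(furan-3-yl)propylidene]-8,12,16-trimethyl-5-(prop-1-en-2-yl)heptadeca-7,11,15-trienoic acid | C=C(C)[C@@H](C/C=C(\C)CC/C=C(/C)CCC=C(C)C)CC/C(=C/CCc1ccoc1)C(=O)O | target

**Step count and risks**

Total steps: 13. Longest linear sequence: 8 steps (3, 4, 5, 6, 7, 11, 12, 13).

Steps most likely to fail:

Step 11. What may go wrong: metalation at a furan C–H or at the allylic O–CH2 in competition with the benzoate-directed deprotonation, erosion of enantioselectivity in the deprotonation, slow or unfaithful 1,2-transfer of the allyl group, or consumption of iodine by sparteine in the telescoped olefination. Fallback: the boron chemistry is moved onto a carbenoid partner that carries neither furan nor allylic ether, and the (Z)-acrylate is built afterwards by olefination.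
- It sets out from 1: O-alkylation with commercial (3-bromopropoxy)(tert-butyl)dimethylsilane (K2CO3, DMF) should give 3-[(tert-butyldimethylsilyl)oxy]propyl 2,4,6-triisopropylbenzoate F1.
- Lithiation–borylation of F1 with 21 and Zweifel olefination with 26, as in step 11 but run in two flasks if needed, should give tert-butyl(dimethyl){[(3S,5E,9Z)-6,10,14-trimethyl-3-(prop-1-en-2-yl)pentadeca-5,9,13-trien-1-yl]oxy}silane F2. The spatial arrangement is that of C5 in 32; the descriptor changes only because the oxygenated arm now outranks the farnesyl CH2.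
- Bu4NF should give (3S,5E,9Z)-6,10,14-trimethyl-3-(prop-1-en-2-yl)pentadeca-5,9,13-trien-1-ol F3.
- I2, PPh3 and imidazole should give the corresponding primary iodide (3S,5E,9Z)-1-iodo-6,10,14-trimethyl-3-(prop-1-en-2-yl)pentadeca-5,9,13-triene F4.
- Alkylation of carbanion 5 with F4 should give methyl (5R,7E,11Z)-2-[bis(2,2,2-trifluoroethoxy)phosphoryl]-8,12,16-trimethyl-5-(prop-1-en-2-yl)heptadeca-7,11,15-trienoate F5.
- Still–Gennari olefination of F5 with aldehyde 11 (KN(SiMe3)2, 18-crown-6) should give methyl (2Z,5R,7E,11Z)-2-[3-(furan-3-yl)propylidene]-8,12,16-trimethyl-5-(prop-1-en-2-yl)heptadeca-7,11,15-trienoate F6.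
- LiOH in THF/MeOH/H2O should then give 32, where the route is rejoined; steps 12 and 13 are not needed on this path.

Step 10. What may go wrong: hydride delivery to the wrong diene terminus (a 2-substituted allylboronate), partial loss of the 2E geometry, or deactivation of the reduced iron catalyst. Fallback: it sets out from 16 and uses classical chain extension.
- Horner–Wadsworth–Emmons reaction with triethyl phosphonoacetate (NaH, THF) and chromatographic removal of the minor 2Z isomer should give ethyl (2E,6Z)-3,7,11-trimethyldodeca-2,6,10-trienoate F7.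
- i-Bu2AlH should give (2E,6Z)-3,7,11-trimethyldodeca-2,6,10-trien-1-ol F8.
- NCS and Me2S in CH2Cl2 should give (2E,6Z)-1-chloro-3,7,11-trimethyldodeca-2,6,10-triene F9.
- Pd2(dba)3-catalysed borylation with B2pin2 (THF, 60 °C) should give 21 with the alkene geometry kept, where the route is rejoined.

Step 13. What may go wrong: Z to E isomerisation of the α-branched enal between the two oxidation stages, and chlorination of the furan or of the trisubstituted alkenes by hypochlorous acid. Fallback: the carboxyl group is carried through the key step at the acid oxidation level as a base-stable orthoester, so no enal is formed.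
- It sets out from 13: LiOH (THF/H2O) should cleave only the methyl ester and give (2Z)-5-(furan-3-yl)-2-{3-[(2,4,6-triisopropylbenzoyl)oxy]propyl}pent-2-enoic acid F10.
- (3-Methyloxetan-3-yl)methanol, EDC and DMAP should give the (3-methyloxetan-3-yl)methyl ester F11.
- BF3·OEt2 (cat.), CH2Cl2, –15 °C should rearrange it to the 4-methyl-2,6,7-trioxabicyclo[2.2.2]octan-1-yl orthoester F12.
- The operation of step 11 on F12 with 21 and 26 should give the coupled (5R) orthoester F13.
- Pyridinium p-toluenesulfonate in MeOH/H2O should open the orthoester to the 3-hydroxy-2-(hydroxymethyl)-2-methylpropyl ester F14, and LiOH should then give 32, where the route is rejoined.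

**Further compounds**

F1 | step 11 | 3-[(tert-butyldimethylsilyl)oxy]propyl 2,4,6-triisopropylbenzoate | CC(C)(C)[Si](C)(C)OCCCOC(=O)c1c(C(C)C)cc(C(C)C)cc1C(C)C
F2 | step 11 | tert-butyl(dimethyl){[(3S,5E,9Z)-6,10,14-trimethyl-3-(prop-1-en-2-yl)pentadeca-5,9,13-trien-1-yl]oxy}silane | C=C(C)[C@@H](C/C=C(\C)CC/C=C(/C)CCC=C(C)C)CCO[Si](C)(C)C(C)(C)C
F3 | step 11 | (3S,5E,9Z)-6,10,14-trimethyl-3-(prop-1-en-2-yl)pentadeca-5,9,13-trien-1-ol | C=C(C)[C@@H](C/C=C(\C)CC/C=C(/C)CCC=C(C)C)CCO
F4 | step 11 | (3S,5E,9Z)-1-iodo-6,10,14-trimethyl-3-(prop-1-en-2-yl)pentadeca-5,9,13-triene | C=C(C)[C@@H](C/C=C(\C)CC/C=C(/C)CCC=C(C)C)CCI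
F5 | step 11 | methyl (5R,7E,11Z)-2-[bis(2,2,2-trifluoroethoxy)phosphoryl]-8,12,16-trimethyl-5-(prop-1-en-2-yl)heptadeca-7,11,15-trienoate (both epimers at C2) | C=C(C)[C@@H](C/C=C(\C)CC/C=C(/C)CCC=C(C)C)CCC(C(=O)OC)P(=O)(OCC(F)(F)F)OCC(F)(F)F
F6 | step 11 | methyl (2Z,5R,7E,11Z)-2-[3-(furan-3-yl)propylidene]-8,12,16-trimethyl-5-(prop-1-en-2-yl)heptadeca-7,11,15-trienoate | C=C(C)[C@@H](C/C=C(\C)CC/C=C(/C)CCC=C(C)C)CC/C(=C/CCc1ccoc1)C(=O)OC
F7 | step 10 | ethyl (2E,6Z)-3,7,11-trimethyldodeca-2,6,10-trienoate | CCOC(=O)/C=C(\C)CC/C=C(/C)CCC=C(C)C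
F8 | step 10 | (2E,6Z)-3,7,11-trimethyldodeca-2,6,10-trien-1-ol | OC/C=C(\C)CC/C=C(/C)CCC=C(C)C
F9 | step 10 | (2E,6Z)-1-chloro-3,7,11-trimethyldodeca-2,6,10-triene | ClC/C=C(\C)CC/C=C(/C)CCC=C(C)C
F10 | step 13 | (2Z)-5-(furan-3-yl)-2-{3-[(2,4,6-triisopropylbenzoyl)oxy]propyl}pent-2-enoic acid | O=C(OCCC/C(=C/CCc1ccoc1)C(=O)O)c1c(C(C)C)cc(C(C)C)cc1C(C)C
F11 | step 13 | (3-methyloxetan-3-yl)methyl (2Z)-5-(furan-3-yl)-2-{3-[(2,4,6-triisopropylbenzoyl)oxy]propyl}pent-2-enoate | O=C(OCCC/C(=C/CCc1ccoc1)C(=O)OCC1(C)COC1)c1c(C(C)C)cc(C(C)C)cc1C(C)C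
F12 | step 13 | (4Z)-7-(furan-3-yl)-4-(4-methyl-2,6,7-trioxabicyclo[2.2.2]octan-1-yl)hept-4-en-1-yl 2,4,6-triisopropylbenzoate | O=C(OCCC/C(=C/CCc1ccoc1)C12OCC(C)(CO1)CO2)c1c(C(C)C)cc(C(C)C)cc1C(C)C
F13 | step 13 | orthoester of 32: the carboxyl carbon of the (2Z,5R,7E,11Z) acid held as 4-methyl-2,6,7-trioxabicyclo[2.2.2]octan-1-yl | C=C(C)[C@@H](C/C=C(\C)CC/C=C(/C)CCC=C(C)C)CC/C(=C/CCc1ccoc1)C12OCC(C)(CO1)CO2
F14 | step 13 | 3-hydroxy-2-(hydroxymethyl)-2-methylpropyl ester of 32 | C=C(C)[C@@H](C/C=C(\C)CC/C=C(/C)CCC=C(C)C)CC/C(=C/CCc1ccoc1)C(=O)OCC(C)(CO)CO
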